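**Retrosynthetic overview**
1. The target is read as a 2,3-seco-labdane: cyclohexane ring B (C5–C10) bridged by the δ-lactone C8–O–C2(=O)–C1–C10 (a 2-oxabicyclo[3.3.1]nonan-3-one), with CMe2CO2H on C5, OH on C6 and the C11–C15 diol chain on C9.
2. Key disconnection C1–C10: 6-exo radical closure of a bromoacetal tethered to the tertiary C8–O onto C10. The enabling feature is that O8 on C8 is 1,3 to C10 across C9 on ring B (cis-diaxial reach) and C10 is the β-carbon of the C6 enone (C6=O, C5=C10), so the oxane ring and the quaternary centre form together.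
3. C5–C4 bond by Negishi coupling of the C5-iodoenone with the Reformatsky reagent of methyl 2-bromo-2-methylpropanoate; C6 oxygen by allylic oxidation of the ring alkene.
4. Side chain by two chelation-controlled additions: Mukaiyama aldol at the C11 aldehyde (C11), then MeMgBr on the vinyl ketone (C13).
5. C8/C9 from Sharpless epoxidation of nerol and SN2 opening with an isopropenyl cuprate; ring order: ring B by ring-closing metathesis (step 3), then the oxane/lactone ring (step 12).

Key step: step 12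

Remark: locants C1–C15 follow the seco-labdane numbering above; the free 6-hydroxy acid and the tertiary δ-lactone of the target are assumed to persist at neutral pH (no γ-lactonisation, no acyl shift to O6 or O11).

Step 1
Reactants: 1 nerol
Product: 2 (2R,3S)-2,3-epoxynerol
Conditions: Ti(OiPr)4 (10 mol%), D-(−)-diethyl tartrate (12 mol%), t-BuOOH, 4 Å MS, CH2Cl2, −20 °C
Reagents that add atoms: tert-butyl hydroperoxide, CC(C)(C)OO
Why: Sharpless asymmetric epoxidation of the Z-allylic alcohol with the D-tartrate complex should deliver oxygen to the face that gives the (2R,3S)-epoxide, which fixes C8 (S) of the target.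

Step 2
Reactants: 2 (2R,3S)-2,3-epoxynerol; 3 isopropenylmagnesium bromide
Product: 4 (2S,3S)-3,7-dimethyl-2-(prop-1-en-2-yl)oct-6-ene-1,3-diol
Conditions: 3 (3 equiv), CuI (10 mol%), THF/Et2O, −30 → 0 °C
Reagents that add atoms: none
Why: Copper-catalysed Grignard opening of a 2,3-epoxy alcohol should occur by SN2 attack at the oxirane carbon bearing CH2OH (the fully substituted carbon is blocked), with inversion, which sets C9 (S) and places O8 and the C11 arm cis in the later ring.

Step 3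
Reactants: 4 (2S,3S)-3,7-dimethyl-2-(prop-1-en-2-yl)oct-6-ene-1,3-diol
Product: 5 (1S,2S)-2-(hydroxymethyl)-1,3-dimethylcyclohex-3-en-1-ol
Conditions: second-generation Hoveyda–Grubbs catalyst (5 mol%), toluene (0.01 M), 80 °C
Reagents that add atoms: none
Why: Ring-closing metathesis between the 1,1-disubstituted and the prenyl-type alkene should close ring B as a trisubstituted cyclohexene with loss of 2-methylpropene, leaving both stereocentres untouched.

Step 4
Reactants: 5 (1S,2S)-2-(hydroxymethyl)-1,3-dimethylcyclohex-3-en-1-ol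
Product: 6 (1R,6S)-6-hydroxy-2,6-dimethylcyclohex-2-ene-1-carbaldehyde
Conditions: TEMPO (10 mol%), PhI(OAc)2 (1.1 equiv), CH2Cl2, 0 °C → rt; used at once
Reagents that add atoms: none
Why: Oxoammonium (TEMPO/PhI(OAc)2) oxidation is selective for the primary alcohol beside the tertiary one and stops at the aldehyde, an α-cyclocitral-type β,γ-unsaturated aldehyde that should survive neutral handling.

Step 5
Reactants: 6 (1R,6S)-6-hydroxy-2,6-dimethylcyclohex-2-ene-1-carbaldehyde; 7 2-(trimethylsilyloxy)buta-1,3-diene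
Product: 8 (5S)-5-hydroxy-5-[(1S,6S)-6-hydroxy-2,6-dimethylcyclohex-2-en-1-yl]pent-1-en-3-one
Conditions: Me2AlCl (2.5 equiv), CH2Cl2, −78 °C; then 7 (2 equiv), −78 °C; aq. Rochelle salt
Reagents that add atoms: none
Why: Chelation-controlled Mukaiyama aldol addition: the aluminium alkoxide of the tertiary C8–OH and the aldehyde oxygen should form a six-membered chelate that the enol silane attacks from the side of H9 (Cram-chelate, 1,3-anti), which sets C11 (S).

Step 6
Reactants: 8 (5S)-5-hydroxy-5-[(1S,6S)-6-hydroxy-2,6-dimethylcyclohex-2-en-1-yl]pent-1-en-3-one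
Product: 9 (5S)-5-[(1S,6S)-6-hydroxy-2,6-dimethylcyclohex-2-en-1-yl]-5-{[2-(trimethylsilyl)ethoxy]methoxy}pent-1-en-3-one
Conditions: SEMCl (1.5 equiv), iPr2NEt, Bu4NI (cat.), CH2Cl2, 0 °C → rt
Reagents that add atoms: 2-(trimethylsilyl)ethoxymethyl chloride, ClCOCC[Si](C)(C)C
Why: Alkylation with SEMCl (Williamson-type acetal ether formation) should be selective for the secondary alcohol over the hindered tertiary one and leaves a chelating acetal oxygen on C11 for step 8.

Step 7
Reactants: 9 (5S)-5-[(1S,6S)-6-hydroxy-2,6-dimethylcyclohex-2-en-1-yl]-5-{[2-(trimethylsilyl)ethoxy]methoxy}pent-1-en-3-one; 10 ethyl vinyl ether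
Product: 11 (5S)-5-[(1S,6S)-6-(2-bromo-1-ethoxyethoxy)-2,6-dimethylcyclohex-2-en-1-yl]-5-{[2-(trimethylsilyl)ethoxy]methoxy}pent-1-en-3-one (both acetal epimers)
Conditions: 10 (4 equiv), NBS (1.5 equiv), CH2Cl2, −40 → 0 °C
Reagents that add atoms: N-bromosuccinimide, O=C1CCC(=O)N1Br
Why: Ueno–Stork bromoacetalisation: the only free hydroxyl (tertiary C8–OH) should capture the bromo-oxocarbenium species formed from NBS and the vinyl ether, which reacts far faster with NBS than the ring alkene, and the new acetal centre is formed as a mixture that converges in step 14.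

Step 8
Reactants: 11 bromoacetal vinyl ketone (as above)
Product: 12 (3R,5S)-5-[(1S,6S)-6-(2-bromo-1-ethoxyethoxy)-2,6-dimethylcyclohex-2-en-1-yl]-3-methyl-5-{[2-(trimethylsilyl)ethoxy]methoxy}pent-1-en-3-ol
Conditions: MeMgBr (2 equiv), CH2Cl2/Et2O, −78 °C
Reagents that add atoms: methylmagnesium bromide, C[Mg]Br
Why: Chelation-controlled Grignard 1,2-addition: magnesium should bridge the ketone and the C11 acetal oxygen and methyl attacks the chair chelate axially (Cram–Reetz 1,3-model), giving the 1,3-syn relation and C13 (R).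

Step 9
Reactants: 12 tertiary alcohol (as above)
Product: 13 (4S,5S)-5-(2-bromo-1-ethoxyethoxy)-4-[(1S,3R)-3-hydroxy-3-methyl-1-{[2-(trimethylsilyl)ethoxy]methoxy}pent-4-en-1-yl]-3,5-dimethylcyclohex-2-en-1-one
Conditions: Rh2(cap)4 (1 mol%, cap = caprolactamate), t-BuOOH (5 equiv), K2CO3 (0.5 equiv), CH2Cl2, rt
Reagents that add atoms: tert-butyl hydroperoxide, CC(C)(C)OO
Why: Dirhodium-catalysed allylic C–H oxidation should convert the C6 methylene, the only unhindered allylic CH2, into the enone carbonyl, while the side-chain vinyl group has no allylic hydrogen and stays inert.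

Step 10
Reactants: 13 enone (as above)
Product: 14 (4S,5S)-5-(2-bromo-1-ethoxyethoxy)-4-[(1S,3R)-3-hydroxy-3-methyl-1-{[2-(trimethylsilyl)ethoxy]methoxy}pent-4-en-1-yl]-2-iodo-3,5-dimethylcyclohex-2-en-1-one
Conditions: I2 (2 equiv), pyridine/CH2Cl2, DMAP (cat.), rt
Reagents that add atoms: iodine, II
Why: α-Iodination of the enone by amine conjugate addition, iodination of the enolate and elimination should place iodine on C5 without forming or touching a stereocentre.

Step 11
Reactants: 14 iodoenone (as above); 15 methyl 2-bromo-2-methylpropanoate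
Product: 17 methyl 2-[(3S,4S)-4-(2-bromo-1-ethoxyethoxy)-3-[(1S,3R)-3-hydroxy-3-methyl-1-{[2-(trimethylsilyl)ethoxy]methoxy}pent-4-en-1-yl]-2,4-dimethyl-6-oxocyclohex-1-en-1-yl]-2-methylpropanoate, via Reformatsky reagent 16 (not isolated)
Conditions: 15, Zn dust, THF, rt; then 14, Pd(dba)2 (5 mol%), P(t-Bu)3 (10 mol%), THF, rt → 50 °C (3 equiv of 16)
Reagents that add atoms: none
Why: Negishi cross-coupling of the alkenyl iodide with the zinc ester enolate (Reformatsky reagent) on zerovalent palladium with a bulky electron-rich phosphine should form the C5–C4 bond with its quaternary carbon; no stereocentre is formed.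

Step 12
Reactants: 17 bromoacetal enone (as above)
Product: 18 methyl 2-[(1S,5S,6R,9S)-3-ethoxy-9-[(1S,3R)-3-hydroxy-3-methyl-1-{[2-(trimethylsilyl)ethoxy]methoxy}pent-4-en-1-yl]-1,5-dimethyl-7-oxo-2-oxabicyclo[3.3.1]nonan-6-yl]-2-methylpropanoate (both C3 acetal epimers)
Conditions: Bu3SnH (1.3 equiv) and AIBN (0.2 equiv) by syringe pump, benzene (5 mM), 80 °C
Reagents that add atoms: none
Why: The tributyltin radical abstracts bromine to give the primary C1 radical, which adds in 6-exo-trig mode to C10, the β-carbon of the C6 enone, and the resulting tertiary α-keto radical at C5 takes hydrogen from Bu3SnH. The closest known reaction type is the Ueno–Stork bromoacetal radical cyclisation, run here as a Giese-type conjugate addition that creates a quaternary centre. It closes the oxane ring O8–C2–C1–C10–C9–C8 by 6-exo-trig attack, which bridges ring B to the 2-oxabicyclo[3.3.1]nonane. C10 is set by the tether, because the axial C8–O can deliver C1 only to its own face (C1 cis to O8 and C11), and C5 is set by hydrogen transfer anti to the new axial C1–C10 bond, the equatorial CMe2CO2Me also being the thermodynamic choice at this epimerisable α-keto centre. The step needs 6-exo addition to win over direct reduction and 1,5-hydrogen shift; the enone LUMO at C10 matches the nucleophilic alkyl radical, C10 is the only acceptor within reach of the two-atom tether, and slow addition keeps the stannane concentration low. Both acetal epimers of 17 should cyclise and are merged when C2 becomes the lactone carbonyl.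

Step 13
Reactants: 18 bridged acetal methyl ester (as above)
Product: 19 2-[(1S,5S,6R,9S)-3-ethoxy-9-[(1S,3R)-3-hydroxy-3-methyl-1-{[2-(trimethylsilyl)ethoxy]methoxy}pent-4-en-1-yl]-1,5-dimethyl-7-oxo-2-oxabicyclo[3.3.1]nonan-6-yl]-2-methylpropanoic acid
Conditions: LiI (10 equiv), EtOAc, reflux; then cold 0.5 M HCl to pH 4
Reagents that add atoms: none
Why: SN2 dealkylation of the methyl ester by iodide attacks O–CH3, so the hindered acyl carbon does not matter, and it should free the C3 acid under neutral conditions before the base-sensitive β-acyloxy ketone exists.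

Step 14
Reactants: 19 bridged acetal acid (as above)
Product: 21 2-[(1S,5S,6R,9S)-9-[(1S,3R)-3-hydroxy-3-methyl-1-{[2-(trimethylsilyl)ethoxy]methoxy}pent-4-en-1-yl]-1,5-dimethyl-3,7-dioxo-2-oxabicyclo[3.3.1]nonan-6-yl]-2-methylpropanoic acid, via lactol 20 (not isolated)
Conditions: AcOH/THF/H2O (3:1:1), 40 °C; evaporate; then TEMPO (20 mol%), PhI(OAc)2 (1.5 equiv), CH2Cl2, rt
Reagents that add atoms: water, O
Why: Mild acetal hydrolysis followed by chemoselective oxoammonium oxidation of the lactol should give the δ-lactone from both acetal epimers, the SEM ether keeping O11 from closing an internal acetal and no secondary alcohol being free.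

Step 15
Reactants: 21 SEM-protected keto lactone acid (as above)
Product: 22 2-[(1S,5S,6R,9S)-9-[(1S,3R)-1,3-dihydroxy-3-methylpent-4-en-1-yl]-1,5-dimethyl-3,7-dioxo-2-oxabicyclo[3.3.1]nonan-6-yl]-2-methylpropanoic acid
Conditions: MgBr2·OEt2 (10 equiv), MeNO2, Et2O, rt
Reagents that add atoms: none
Why: Magnesium bromide-mediated SEM ether cleavage (chelation, bromide attack at silicon, fragmentation) should free the C11 alcohol without base, sparing the β-acyloxy ketone and the tertiary allylic alcohol.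

Step 16
Reactants: 22 keto lactone diol acid (as above)
Product: 23 2-[(1S,5R,6R,7R,9S)-9-[(1S,3R)-1,3-dihydroxy-3-methylpent-4-en-1-yl]-7-hydroxy-1,5-dimethyl-3-oxo-2-oxabicyclo[3.3.1]nonan-6-yl]-2-methylpropanoic acid (CNP0297019.1)
Conditions: NaBH4 (3 equiv), CeCl3·7H2O (1.5 equiv), MeOH/THF, −78 → −40 °C; pH 6 phosphate buffer
Reagents that add atoms: none
Why: Luche reduction: hydride should reach the C6 carbonyl only from the exo face of the 2-oxabicyclo[3.3.1]nonane, the endo face being covered by the lactone bridge, which gives the endo (6R) alcohol cis to O8 and C4 while the lactone and the carboxylate stay intact at low temperature.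

**Compound list**
1 | nerol, (2Z)-3,7-dimethylocta-2,6-dien-1-ol | CC(C)=CCC/C(C)=C\CO | starting material
2 | (2R,3S)-2,3-epoxynerol, [(2R,3S)-3-methyl-3-(4-methylpent-3-en-1-yl)oxiran-2-yl]methanol | CC(C)=CCC[C@]1(C)O[C@@H]1CO | intermediate
3 | isopropenylmagnesium bromide | C=C(C)[Mg]Br | starting material
4 | (2S,3S)-3,7-dimethyl-2-(prop-1-en-2-yl)oct-6-ene-1,3-diol | OC[C@H](C(C)=C)[C@@](C)(O)CCC=C(C)C | intermediate
5 | (1S,2S)-2-(hydroxymethyl)-1,3-dimethylcyclohex-3-en-1-ol | OC[C@@H]1C(C)=CCC[C@]1(C)O | intermediate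
6 | (1R,6S)-6-hydroxy-2,6-dimethylcyclohex-2-ene-1-carbaldehyde | O=C[C@@H]1C(C)=CCC[C@]1(C)O | intermediate
7 | 2-(trimethylsilyloxy)buta-1,3-diene | C=CC(=C)O[Si](C)(C)C | starting material
8 | (5S)-5-hydroxy-5-[(1S,6S)-6-hydroxy-2,6-dimethylcyclohex-2-en-1-yl]pent-1-en-3-one | C=CC(=O)C[C@H](O)[C@@H]1C(C)=CCC[C@]1(C)O | intermediate
9 | (5S)-5-[(1S,6S)-6-hydroxy-2,6-dimethylcyclohex-2-en-1-yl]-5-{[2-(trimethylsilyl)ethoxy]methoxy}pent-1-en-3-one | C=CC(=O)C[C@H](OCOCC[Si](C)(C)C)[C@@H]1C(C)=CCC[C@]1(C)O | intermediate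
10 | ethyl vinyl ether (ethoxyethene) | C=COCC | starting material
11 | (5S)-5-[(1S,6S)-6-(2-bromo-1-ethoxyethoxy)-2,6-dimethylcyclohex-2-en-1-yl]-5-{[2-(trimethylsilyl)ethoxy]methoxy}pent-1-en-3-one, acetal epimers | C=CC(=O)C[C@H](OCOCC[Si](C)(C)C)[C@@H]1C(C)=CCC[C@]1(C)OC(CBr)OCC | intermediate
12 | (3R,5S)-5-[(1S,6S)-6-(2-bromo-1-ethoxyethoxy)-2,6-dimethylcyclohex-2-en-1-yl]-3-methyl-5-{[2-(trimethylsilyl)ethoxy]methoxy}pent-1-en-3-ol, acetal epimers | C=C[C@](C)(O)C[C@H](OCOCC[Si](C)(C)C)[C@@H]1C(C)=CCC[C@]1(C)OC(CBr)OCC | intermediate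
13 | (4S,5S)-5-(2-bromo-1-ethoxyethoxy)-4-[(1S,3R)-3-hydroxy-3-methyl-1-{[2-(trimethylsilyl)ethoxy]methoxy}pent-4-en-1-yl]-3,5-dimethylcyclohex-2-en-1-one, acetal epimers | C=C[C@](C)(O)C[C@H](OCOCC[Si](C)(C)C)[C@@H]1C(C)=CC(=O)C[C@]1(C)OC(CBr)OCC | intermediate
14 | 2-iodo derivative of 13 (iodine on C5) | C=C[C@](C)(O)C[C@H](OCOCC[Si](C)(C)C)[C@@H]1C(C)=C(I)C(=O)C[C@]1(C)OC(CBr)OCC | intermediate
15 | methyl 2-bromo-2-methylpropanoate | COC(=O)C(C)(C)Br | starting material
16 | Reformatsky reagent, bromo(1-methoxy-2-methyl-1-oxopropan-2-yl)zinc | COC(=O)C(C)(C)[Zn]Br | intermediate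
17 | methyl 2-[(3S,4S)-4-(2-bromo-1-ethoxyethoxy)-3-[(1S,3R)-3-hydroxy-3-methyl-1-{[2-(trimethylsilyl)ethoxy]methoxy}pent-4-en-1-yl]-2,4-dimethyl-6-oxocyclohex-1-en-1-yl]-2-methylpropanoate, acetal epimers | C=C[C@](C)(O)C[C@H](OCOCC[Si](C)(C)C)[C@@H]1C(C)=C(C(C)(C)C(=O)OC)C(=O)C[C@]1(C)OC(CBr)OCC | intermediate
18 | methyl 2-[(1S,5S,6R,9S)-3-ethoxy-9-[(1S,3R)-3-hydroxy-3-methyl-1-{[2-(trimethylsilyl)ethoxy]methoxy}pent-4-en-1-yl]-1,5-dimethyl-7-oxo-2-oxabicyclo[3.3.1]nonan-6-yl]-2-methylpropanoate, C3 epimers | C=C[C@](C)(O)C[C@H](OCOCC[Si](C)(C)C)[C@@H]1[C@]2(C)CC(OCC)O[C@@]1(C)CC(=O)[C@H]2C(C)(C)C(=O)OC | intermediate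
19 | carboxylic acid of 18 | C=C[C@](C)(O)C[C@H](OCOCC[Si](C)(C)C)[C@@H]1[C@]2(C)CC(OCC)O[C@@]1(C)CC(=O)[C@H]2C(C)(C)C(=O)O | intermediate
20 | lactol of 19 (3-hydroxy in place of 3-ethoxy), C3 epimers | C=C[C@](C)(O)C[C@H](OCOCC[Si](C)(C)C)[C@@H]1[C@]2(C)CC(O)O[C@@]1(C)CC(=O)[C@H]2C(C)(C)C(=O)O | intermediate
21 | 2-[(1S,5S,6R,9S)-9-[(1S,3R)-3-hydroxy-3-methyl-1-{[2-(trimethylsilyl)ethoxy]methoxy}pent-4-en-1-yl]-1,5-dimethyl-3,7-dioxo-2-oxabicyclo[3.3.1]nonan-6-yl]-2-methylpropanoic acid | C=C[C@](C)(O)C[C@H](OCOCC[Si](C)(C)C)[C@@H]1[C@]2(C)CC(=O)O[C@@]1(C)CC(=O)[C@H]2C(C)(C)C(=O)O | intermediate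
22 | 2-[(1S,5S,6R,9S)-9-[(1S,3R)-1,3-dihydroxy-3-methylpent-4-en-1-yl]-1,5-dimethyl-3,7-dioxo-2-oxabicyclo[3.3.1]nonan-6-yl]-2-methylpropanoic acid | C=C[C@](C)(O)C[C@H](O)[C@@H]1[C@]2(C)CC(=O)O[C@@]1(C)CC(=O)[C@H]2C(C)(C)C(=O)O | intermediate
23 | 2-[(1S,5R,6R,7R,9S)-9-[(1S,3R)-1,3-dihydroxy-3-methylpent-4-en-1-yl]-7-hydroxy-1,5-dimethyl-3-oxo-2-oxabicyclo[3.3.1]nonan-6-yl]-2-methylpropanoic acid (CNP0297019.1) | C=C[C@](C)(O)C[C@H](O)[C@@H]1[C@]2(C)CC(=O)O[C@@]1(C)C[C@@H](O)[C@H]2C(C)(C)C(=O)O | target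

**Totals**
Total step count: 16. Longest linear sequence: 16 steps (from nerol).

**Steps most likely to fail**

Step 12 (key step). Hydrogen transfer from the stannane to the primary radical, or a 1,5-hydrogen shift, may outrun addition to the crowded, twisted tetrasubstituted enone, so that the cyclisation does not take place. The fallback replaces the radical closure by an anionic one; it sets out from 17 and comes back at 21. The tertiary allylic alcohol of 17 is silylated (TESCl, imidazole, DMAP, DMF) to the triethylsilyl ether F3. The bromoacetal is removed by zinc-mediated reductive elimination (Zn, NH4Cl, EtOH, 60 °C) to the tertiary alcohol F4. Acylation with Meldrum's acid (toluene, 100 °C) gives the malonic acid half ester F5. Intramolecular 6-exo Michael addition (Cs2CO3, MeCN, rt) closes the same C1–C10 bond to the α-carboxy lactone F6. Thermal decarboxylation (toluene/pyridine, 90 °C) gives the keto lactone methyl ester F7. LiI demethylation gives the acid F8, and HF·pyridine removes the silyl group to give 21.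

Step 11. Oxidative addition and transmetalation at the alkenyl iodide flanked by a methyl group and a carbonyl may be too slow, so that protodeiodination and enolate decomposition take over. The fallback builds the C5–C4 bond by radical alkylation of an enol silane; it sets out from 13 and comes back at 17. Conjugate reduction of 13 with [(Ph3P)CuH]6 and Me3SiCl gives the trimethylsilyl enol ether F1. Photoredox alkylation with 15 (Ru(bpy)3Cl2, blue light, DMF) gives the γ-keto ester F2. Dehydrogenation with IBX (DMSO, 70 °C), possible only towards C10, gives 17.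

Step 16. The alkoxyborate formed at C6 sits next to the lactone carbonyl and the C3 acid, so acyl migration to O6 or O11 or γ-lactonisation may compete with simple reduction. The fallback sets the C6 alcohol before the lactone exists and ends with a fluoride deprotection; it sets out from 19 and comes back at 23. NaBH4 reduction of 19 (MeOH, 0 °C, exo attack) gives the hydroxy acid acetal F9. Silylation of the secondary alcohol (TBSOTf, 2,6-lutidine, −78 °C) gives the silyl ether F10. Hydrolysis and oxidation as in step 14 give the lactone F11. MgBr2·OEt2/MeNO2 removes the SEM group to give the alcohol F12, and buffered HF·pyridine gives 23.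

**Further compounds**
F1 | step 11 | trimethylsilyl enol ether (C6–OSiMe3, C5=C6) from conjugate reduction of 13, C10 epimers | C=C[C@](C)(O)C[C@H](OCOCC[Si](C)(C)C)[C@@H]1C(C)C=C(O[Si](C)(C)C)C[C@]1(C)OC(CBr)OCC
F2 | step 11 | saturated C6 ketone bearing CMe2CO2Me on C5, C5/C10 epimers | C=C[C@](C)(O)C[C@H](OCOCC[Si](C)(C)C)[C@@H]1C(C)C(C(C)(C)C(=O)OC)C(=O)C[C@]1(C)OC(CBr)OCC
F3 | step 12 | 17 with the C13 hydroxyl as triethylsilyl ether | C=C[C@](C)(O[Si](CC)(CC)CC)C[C@H](OCOCC[Si](C)(C)C)[C@@H]1C(C)=C(C(C)(C)C(=O)OC)C(=O)C[C@]1(C)OC(CBr)OCC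
F4 | step 12 | F3 with free tertiary C8–OH (bromoacetal removed) | C=C[C@](C)(O[Si](CC)(CC)CC)C[C@H](OCOCC[Si](C)(C)C)[C@@H]1C(C)=C(C(C)(C)C(=O)OC)C(=O)C[C@]1(C)O
F5 | step 12 | C8–O malonic acid half ester of F4 | C=C[C@](C)(O[Si](CC)(CC)CC)C[C@H](OCOCC[Si](C)(C)C)[C@@H]1C(C)=C(C(C)(C)C(=O)OC)C(=O)C[C@]1(C)OC(=O)CC(=O)O
F6 | step 12 | bridged δ-lactone with CO2H on C1 (C1 epimers), methyl ester at C3 | C=C[C@](C)(O[Si](CC)(CC)CC)C[C@H](OCOCC[Si](C)(C)C)[C@@H]1[C@]2(C)C(C(=O)O)C(=O)O[C@@]1(C)CC(=O)[C@H]2C(C)(C)C(=O)OC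
F7 | step 12 | keto lactone methyl ester, C13–OSiEt3, C11–OSEM | C=C[C@](C)(O[Si](CC)(CC)CC)C[C@H](OCOCC[Si](C)(C)C)[C@@H]1[C@]2(C)CC(=O)O[C@@]1(C)CC(=O)[C@H]2C(C)(C)C(=O)OC
F8 | step 12 | carboxylic acid of F7 | C=C[C@](C)(O[Si](CC)(CC)CC)C[C@H](OCOCC[Si](C)(C)C)[C@@H]1[C@]2(C)CC(=O)O[C@@]1(C)CC(=O)[C@H]2C(C)(C)C(=O)O
F9 | step 16 | (7R)-hydroxy acid of 19 (C6 alcohol, bridged ethyl acetal) | C=C[C@](C)(O)C[C@H](OCOCC[Si](C)(C)C)[C@@H]1[C@]2(C)CC(OCC)O[C@@]1(C)C[C@@H](O)[C@H]2C(C)(C)C(=O)O
F10 | step 16 | F9 with C6–O as tert-butyldimethylsilyl ether | C=C[C@](C)(O)C[C@H](OCOCC[Si](C)(C)C)[C@@H]1[C@]2(C)CC(OCC)O[C@@]1(C)C[C@@H](O[Si](C)(C)C(C)(C)C)[C@H]2C(C)(C)C(=O)O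
F11 | step 16 | δ-lactone from F10 (C6–OTBS, C11–OSEM) | C=C[C@](C)(O)C[C@H](OCOCC[Si](C)(C)C)[C@@H]1[C@]2(C)CC(=O)O[C@@]1(C)C[C@@H](O[Si](C)(C)C(C)(C)C)[C@H]2C(C)(C)C(=O)O
F12 | step 16 | F11 with free C11–OH (C6–OTBS) | C=C[C@](C)(O)C[C@H](O)[C@@H]1[C@]2(C)CC(=O)O[C@@]1(C)C[C@@H](O[Si](C)(C)C(C)(C)C)[C@H]2C(C)(C)C(=O)O
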